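**Strategy.** The seven-membered ring is opened at C6–C7 and C8–C9 (longipinane numbering), which removes C7–C8 as a two-carbon unit and leaves a bicyclo[3.1.1]heptane. Its four-membered ring (C4–C5–C11–C10) holds an isopropenyl group on C5 and a formyl group on C10 in a cis-1,3 relation, both on the face away from the C1–C3 bridge and about 3 Å apart. In the key step an iron hydride turns the isopropenyl group into the tertiary C6 radical, which adds to acrolein (C6–C7); the iron enolate then closes the ring by aldol addition to the formyl carbon C9 (C8–C9). Later steps excise the extra formyl carbon and set C7–C9 by reagent control.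

Key step: step 12

Remark: tricyclic compounds carry longipinane numbering (C1 = carbonyl carbon of the target, C2=C3, C4, C5, C6 = CMe2, C7–C9 = oxygenated carbons, C10 = C–CH3, C11); bicyclic ones are numbered as bicyclo[3.1.1]heptanes, and on a one-carbon bridge (C6, C7) "anti" means pointing away from the C2–C4 bridge.
Remark: the (S,S) enantiomer of the bisphosphoramide in step 4 is assumed to be the one that sends the dienolate to the Si face of enal 3.

Step 1
Reactants: 1 1-(benzyloxy)propan-2-one
Product: 2 (2E)-4-(benzyloxy)-N-methoxy-N,3-dimethylbut-2-enamide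
Conditions: (EtO)2P(O)CH2C(O)N(OMe)Me, NaH, THF, 0 °C to rt
Reagents that add atoms: diethyl [2-[methoxy(methyl)amino]-2-oxoethyl]phosphonate, CCOP(=O)(CC(=O)N(C)OC)OCC
Why: Horner–Wadsworth–Emmons olefination of the alkoxy ketone should give mainly the E enamide (amide trans to the larger CH2OBn group), the minor Z isomer being removed by chromatography.

Step 2
Reactants: 2 (2E)-4-(benzyloxy)-N-methoxy-N,3-dimethylbut-2-enamide
Product: 3 (2E)-4-(benzyloxy)-3-methylbut-2-enal
Conditions: DIBAL-H, THF, −78 °C; aq. Rochelle salt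
Reagents that add atoms: none
Why: Reduction of the Weinreb amide stops at the aldehyde because the chelated tetrahedral intermediate survives until work-up, and the alkene geometry is untouched.

Step 3
Reactants: 4 methyl 3-methylbut-2-enoate
Product: 5 tert-butyl[(1-methoxy-3-methylbuta-1,3-dien-1-yl)oxy]dimethylsilane
Conditions: LDA, THF/DMPU, −78 °C; TBSCl
Reagents that add atoms: tert-butyl(chloro)dimethylsilane, CC(C)(C)[Si](C)(C)Cl
Why: γ-Deprotonation of the enoate and O-silylation of the extended enolate should give the silyl dienol ether needed for a vinylogous Mukaiyama aldol reaction.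

Step 4
Reactants: 3 (2E)-4-(benzyloxy)-3-methylbut-2-enal; 5 silyl dienol ether
Product: 6 methyl (2E,5S,6E)-8-(benzyloxy)-5-hydroxy-3,7-dimethylocta-2,6-dienoate
Conditions: SiCl4, (S,S)-binaphthyldiamine-derived bisphosphoramide (5 mol%), i-Pr2NEt (10 mol%), CH2Cl2, −78 °C; aq. KF/KH2PO4
Reagents that add atoms: none
Why: Vinylogous Mukaiyama aldol reaction under chiral Lewis-base activation of SiCl4 should join the γ-carbon of 5 to the Si face of enal 3, which sets the 5S carbinol by catalyst control and leaves the 2E enoate.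

Step 5
Reactants: 6 methyl (2E,5S,6E)-8-(benzyloxy)-5-hydroxy-3,7-dimethylocta-2,6-dienoate
Product: 7 methyl (2E,5S,6E)-8-(benzyloxy)-5-[(tert-butyldimethylsilyl)oxy]-3,7-dimethylocta-2,6-dienoate
Conditions: TBSCl, imidazole, DMF, rt
Reagents that add atoms: tert-butyl(chloro)dimethylsilane, CC(C)(C)[Si](C)(C)Cl
Why: Standard silylation of the secondary allylic alcohol; the silyl ether prevents lactonisation and is the stereocontrol element of step 7.

Step 6
Reactants: 7 methyl (2E,5S,6E)-8-(benzyloxy)-5-[(tert-butyldimethylsilyl)oxy]-3,7-dimethylocta-2,6-dienoate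
Product: 8 (2E,5S,6E)-8-(benzyloxy)-5-[(tert-butyldimethylsilyl)oxy]-3,7-dimethylocta-2,6-dienoic acid
Conditions: LiOH, THF/MeOH/H2O, 40 °C; then 1 M HCl to pH 4, 0 °C
Reagents that add atoms: lithium hydroxide, [Li+].[OH-]
Why: Saponification of the methyl ester; the secondary silyl ether and both alkene geometries should survive hydroxide and a cold, mildly acidic work-up.

Step 7
Reactants: 8 (2E,5S,6E)-8-(benzyloxy)-5-[(tert-butyldimethylsilyl)oxy]-3,7-dimethylocta-2,6-dienoic acid
Product: 11 (1R,4S,5R,7R)-7-[(benzyloxy)methyl]-4-[(tert-butyldimethylsilyl)oxy]-7-methyl-2-methylidenebicyclo[3.1.1]heptan-6-one, via acid chloride 9 (not isolated), via vinylketene 10 (not isolated)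
Conditions: 1-chloro-N,N,2-trimethylprop-1-en-1-amine, CH2Cl2, 0 °C to rt; then Et3N, toluene, 110 °C, slow addition at high dilution
Reagents that add atoms: none
Why: The chloroenamine gives acid chloride 9 under neutral conditions, triethylamine removes a γ-hydrogen of the cis methyl group to give vinylketene 10, and its intramolecular [2+2] cycloaddition to the trisubstituted alkene (carbonyl carbon to the CH terminus, ketene α-carbon to the methyl-bearing carbon) should close the bicyclo[3.1.1]heptan-6-one, the E alkene placing CH2OBn anti on C7 and allylic 1,3-strain between the carbinol hydrogen and the cis methyl group letting the 5S centre choose the alkene face.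

Step 8
Reactants: 11 bicyclic ketone
Product: 12 (1R,2S,4S,5R,7R)-4-[(tert-butyldimethylsilyl)oxy]-7-(hydroxymethyl)-2,7-dimethylbicyclo[3.1.1]heptan-6-one
Conditions: H2 (1 atm), 10% Pd/C, EtOAc, rt
Reagents that add atoms: none
Why: Heterogeneous hydrogenation should saturate the exocyclic methylene from the face of the C6 carbonyl bridge (away from the substituted C7 bridge) and cleave the benzyl ether in the same operation; the new C2 centre becomes trigonal again in step 20.

Step 9
Reactants: 12 hydroxy ketone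
Product: 14 (1S,2S,4S,5R,6S,7R)-6-acetyl-4-[(tert-butyldimethylsilyl)oxy]-7-(hydroxymethyl)-2,7-dimethylbicyclo[3.1.1]heptane, via enol ether 13 (not isolated)
Conditions: Ph3P(Cl)CH(OMe)CH3, KHMDS, THF, −78 to 50 °C; aq. oxalic acid, THF, rt; K2CO3, MeOH, rt
Reagents that add atoms: (1-methoxyethyl)triphenylphosphonium chloride, COC(C)[P+](c1ccccc1)(c1ccccc1)c1ccccc1.[Cl-]; water, O
Why: Wittig alkoxyalkylidenation gives enol ether 13, whose hydrolysis gives the methyl ketone, and base equilibration of the epimerisable C6 centre should favour the acetyl group anti, where it avoids the C4 silyloxy group and is held as the cyclic hemiketal with the cis CH2OH group.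

Step 10
Reactants: 14 methyl ketone
Product: 15 (1S,2S,4S,5R,6S,7R)-4-[(tert-butyldimethylsilyl)oxy]-7-(hydroxymethyl)-2,7-dimethyl-6-(prop-1-en-2-yl)bicyclo[3.1.1]heptane
Conditions: Ph3PCH3Br, KOt-Bu, THF, 60 °C
Reagents that add atoms: methyltriphenylphosphonium bromide, C[P+](c1ccccc1)(c1ccccc1)c1ccccc1.[Br-]
Why: Wittig methylenation of the ketone (the hemiketal opens under the basic conditions) gives the isopropenyl group, and C6 keeps the thermodynamic configuration reached in step 9.

Step 11
Reactants: 15 isopropenyl alcohol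
Product: 16 (1S,2S,4S,5R,6S,7R)-4-[(tert-butyldimethylsilyl)oxy]-2,7-dimethyl-6-(prop-1-en-2-yl)bicyclo[3.1.1]heptane-7-carbaldehyde
Conditions: Dess–Martin periodinane, NaHCO3, CH2Cl2, 0 °C
Reagents that add atoms: none
Why: Buffered Dess–Martin oxidation of the neopentyl primary alcohol gives the non-enolisable aldehyde without touching the alkene; 16 is used at once so that an intramolecular carbonyl-ene reaction cannot compete.

Step 12
Reactants: 16 isopropenyl aldehyde; 17 acrolein (prop-2-enal)
Product: 19 1-[(tert-butyldimethylsilyl)oxy]longipin-8-ene-8-carbaldehyde, via aldol 18 (not isolated)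
Conditions: Fe(acac)3 (30 mol%), PhSiH3, 17 (3 equiv), EtOH/(CH2OH)2, 0 °C to rt; then MsCl, Et3N, CH2Cl2, 0 °C to rt
Reagents that add atoms: none
Why: Hydrogen-atom transfer from the iron hydride to the isopropenyl CH2 gives the tertiary C6 radical with C5 already fixed, this nucleophilic radical adds to acrolein to form C6–C7, the α-formyl radical is reduced to the iron enolate, and the enolate carbon C8 attacks the neighbouring formyl carbon C9 to form C8–C9, after which mesylation eliminates aldol 18 to the enal. The closest known reaction type is the hydrogen-atom-transfer-initiated radical–polar crossover annulation (Giese addition then aldol) of alkenes that carry a carbonyl group with enals. The seven-membered ring closes in the aldol step by 7-exo-trig attack, made easy because C6 and C9 sit cis-1,3 on the four-membered ring and point the same way. The new stereocentres at C8 and C9 are not controlled and need not be, since both become trigonal in 19. The step needs the radical to add to acrolein faster than it abstracts the formyl hydrogen or opens the four-membered ring, which the excess of acrolein and the saturated, non-stabilising C1–C3 bridge are meant to secure, and it needs selective hydrogen-atom transfer, secured because the isopropenyl group is the only alkene in 16.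

Step 13
Reactants: 19 enal
Product: 20 tert-butyl(longipin-8-en-1-yloxy)dimethylsilane
Conditions: RhCl(PPh3)3 (1.05 equiv), toluene, 110 °C
Reagents that add atoms: none
Why: Tsuji–Wilkinson decarbonylation of the enal (insertion into the formyl C–H bond, CO extrusion, reductive elimination) removes the extra carbon and leaves the cis C8=C9 alkene in place.

Step 14
Reactants: 20 cycloheptene
Product: 21 1-[(tert-butyldimethylsilyl)oxy]longipin-8-en-7-one
Conditions: Rh2(cap)4 (dirhodium tetracaprolactamate, 1 mol%), t-BuOOH (70% aq.), K2CO3, CH2Cl2, rt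
Reagents that add atoms: tert-butyl hydroperoxide, CC(C)(C)OO
Why: Dirhodium-catalysed allylic oxidation attacks the only allylic CH2 group (C7; C10 is quaternary) and gives the enone.

Step 15
Reactants: 21 enone
Product: 22 (7R)-1-[(tert-butyldimethylsilyl)oxy]longipin-8-en-7-ol
Conditions: (S)-2-methyl-CBS-oxazaborolidine (20 mol%), BH3·SMe2, THF, −40 °C; MeOH
Reagents that add atoms: none
Why: Corey–Bakshi–Shibata reduction, with the quaternary C6 as the large and the vinylic C8 as the small substituent, should deliver hydride to the face that gives the 7R allylic alcohol, so that C7 is set by reagent control.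

Step 16
Reactants: 22 allylic alcohol
Product: 23 (7R)-1,7-bis[(tert-butyldimethylsilyl)oxy]longipin-8-ene
Conditions: TBSOTf, 2,6-lutidine, CH2Cl2, 0 °C to rt
Reagents that add atoms: tert-butyldimethylsilyl trifluoromethanesulfonate, CC(C)(C)[Si](C)(C)OS(=O)(=O)C(F)(F)F
Why: The silyl triflate silylates the hindered allylic alcohol, and the silyl ether then shields one face of the C8=C9 alkene.

Step 17
Reactants: 23 bis-silyl ether
Product: 24 1,7-bis[(tert-butyldimethylsilyl)oxy]longipinane-8,9-diol
Conditions: OsO4 (10 mol%), NMO, acetone/H2O, rt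
Reagents that add atoms: 4-methylmorpholine 4-oxide, C[N+]1([O-])CCOCC1; water, O
Why: Upjohn dihydroxylation should occur on the alkene face opposite the allylic silyloxy group, which gives the 8,9-cis-diol trans to the C7 oxygen.

Step 18
Reactants: 24 diol
Product: 25 1,7-bis[(tert-butyldimethylsilyl)oxy]longipinane-8,9-diyl bis[(2Z)-2-methylbut-2-enoate]
Conditions: angelic acid, 2,4,6-trichlorobenzoyl chloride, Et3N, toluene, rt; then 24, toluene, 80 °C
Reagents that add atoms: angelic acid ((2Z)-2-methylbut-2-enoic acid), C/C=C(/C)C(=O)O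
Why: Yamaguchi esterification through the mixed anhydride, run without DMAP, should acylate both hindered secondary alcohols while keeping the Z geometry of the acyl groups.

Step 19
Reactants: 25 bis-angelate
Product: 26 1-hydroxy-7-[(tert-butyldimethylsilyl)oxy]longipinane-8,9-diyl bis[(2Z)-2-methylbut-2-enoate]
Conditions: HF·pyridine, pyridine, THF, 0 °C
Reagents that add atoms: none
Why: Fluoride should cleave the less hindered C1 silyl ether first, because the C7 silyl ether is flanked by the quaternary C6 and the C8 ester.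

Step 20
Reactants: 26 C1 alcohol
Product: 28 7-[(tert-butyldimethylsilyl)oxy]-1-oxolongipin-2-ene-8,9-diyl bis[(2Z)-2-methylbut-2-enoate], via ketone 27 (not isolated)
Conditions: IBX (2-iodoxybenzoic acid, 4 equiv), DMSO, 75 °C
Reagents that add atoms: none
Why: IBX oxidises the alcohol to ketone 27 and then dehydrogenates it towards C2–C3, the only enolisable side because C11 is a bridgehead, which gives the enone.

Step 21
Reactants: 28 silyl-protected enone
Product: 29 (4R,5S,7S,8R,9S,10R,11R)-7-hydroxy-1-oxolongipin-2-ene-8,9-diyl bis[(2Z)-2-methylbut-2-enoate]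
Conditions: HF·pyridine, THF, rt to 40 °C
Reagents that add atoms: none
Why: Acidic fluoride removes the last silyl ether without base, so that neither acyl migration nor angelate-to-tiglate isomerisation should occur.

**Compound list**

1 | 1-(benzyloxy)propan-2-one | CC(=O)COCc1ccccc1 | starting material
2 | (2E)-4-(benzyloxy)-N-methoxy-N,3-dimethylbut-2-enamide | CON(C)C(=O)/C=C(\C)COCc1ccccc1 | intermediate
3 | (2E)-4-(benzyloxy)-3-methylbut-2-enal | O=C/C=C(\C)COCc1ccccc1 | intermediate
4 | methyl 3-methylbut-2-enoate | COC(=O)C=C(C)C | starting material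
5 | tert-butyl[(1-methoxy-3-methylbuta-1,3-dien-1-yl)oxy]dimethylsilane (1Z isomer drawn; the geometry is of no consequence) | CO/C(O[Si](C)(C)C(C)(C)C)=C/C(C)=C | intermediate
6 | methyl (2E,5S,6E)-8-(benzyloxy)-5-hydroxy-3,7-dimethylocta-2,6-dienoate | COC(=O)/C=C(\C)C[C@H](O)/C=C(\C)COCc1ccccc1 | intermediate
7 | methyl (2E,5S,6E)-8-(benzyloxy)-5-[(tert-butyldimethylsilyl)oxy]-3,7-dimethylocta-2,6-dienoate | COC(=O)/C=C(\C)C[C@H](O[Si](C)(C)C(C)(C)C)/C=C(\C)COCc1ccccc1 | intermediate
8 | (2E,5S,6E)-8-(benzyloxy)-5-[(tert-butyldimethylsilyl)oxy]-3,7-dimethylocta-2,6-dienoic acid | OC(=O)/C=C(\C)C[C@H](O[Si](C)(C)C(C)(C)C)/C=C(\C)COCc1ccccc1 | intermediate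
9 | (2E,5S,6E)-8-(benzyloxy)-5-[(tert-butyldimethylsilyl)oxy]-3,7-dimethylocta-2,6-dienoyl chloride | ClC(=O)/C=C(\C)C[C@H](O[Si](C)(C)C(C)(C)C)/C=C(\C)COCc1ccccc1 | intermediate (not isolated)
10 | (5S,6E)-8-(benzyloxy)-5-[(tert-butyldimethylsilyl)oxy]-7-methyl-3-methylideneocta-1,6-dien-1-one (vinylketene) | O=C=CC(=C)C[C@H](O[Si](C)(C)C(C)(C)C)/C=C(\C)COCc1ccccc1 | intermediate (not isolated)
11 | (1R,4S,5R,7R)-7-[(benzyloxy)methyl]-4-[(tert-butyldimethylsilyl)oxy]-7-methyl-2-methylidenebicyclo[3.1.1]heptan-6-one (CH2OBn anti and CH3 syn on C7; OTBS on the side of the C6 bridge) | O=C1[C@H]2[C@@H](O[Si](C)(C)C(C)(C)C)CC(=C)[C@@H]1[C@@]2(C)COCc1ccccc1 | intermediate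
12 | (1R,2S,4S,5R,7R)-4-[(tert-butyldimethylsilyl)oxy]-7-(hydroxymethyl)-2,7-dimethylbicyclo[3.1.1]heptan-6-one (C2 methyl on the side of the C7 bridge) | O=C1[C@H]2[C@@H](O[Si](C)(C)C(C)(C)C)C[C@H](C)[C@@H]1[C@@]2(C)CO | intermediate
13 | 4-[(tert-butyldimethylsilyl)oxy]-7-(hydroxymethyl)-6-(1-methoxyethylidene)-2,7-dimethylbicyclo[3.1.1]heptane (ring stereocentres as in 12; E/Z mixture at the enol ether) | COC(C)=C1[C@H]2[C@@H](O[Si](C)(C)C(C)(C)C)C[C@H](C)[C@@H]1[C@@]2(C)CO | intermediate (not isolated)
14 | (1S,2S,4S,5R,6S,7R)-6-acetyl-4-[(tert-butyldimethylsilyl)oxy]-7-(hydroxymethyl)-2,7-dimethylbicyclo[3.1.1]heptane (acetyl anti on C6, cis to CH2OH; in equilibrium with its cyclic hemiketal) | CC(=O)[C@@H]1[C@H]2[C@@H](O[Si](C)(C)C(C)(C)C)C[C@H](C)[C@@H]1[C@@]2(C)CO | intermediate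
15 | (1S,2S,4S,5R,6S,7R)-4-[(tert-butyldimethylsilyl)oxy]-7-(hydroxymethyl)-2,7-dimethyl-6-(prop-1-en-2-yl)bicyclo[3.1.1]heptane (isopropenyl anti on C6, cis to CH2OH) | CC(=C)[C@@H]1[C@H]2[C@@H](O[Si](C)(C)C(C)(C)C)C[C@H](C)[C@@H]1[C@@]2(C)CO | intermediate
16 | (1S,2S,4S,5R,6S,7R)-4-[(tert-butyldimethylsilyl)oxy]-2,7-dimethyl-6-(prop-1-en-2-yl)bicyclo[3.1.1]heptane-7-carbaldehyde (isopropenyl and CHO both anti, cis-1,3) | CC(=C)[C@@H]1[C@H]2[C@@H](O[Si](C)(C)C(C)(C)C)C[C@H](C)[C@@H]1[C@@]2(C)C=O | intermediate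
17 | acrolein (prop-2-enal) | C=CC=O | starting material
18 | 1-[(tert-butyldimethylsilyl)oxy]-9-hydroxylongipinane-8-carbaldehyde (ring fusion as in 29; C1–OTBS on the side of C5, C3–CH3 on the side of C10; mixture at C8 and C9) | O=CC1CC(C)(C)[C@@H]2[C@H]3[C@@H](O[Si](C)(C)C(C)(C)C)C[C@H](C)[C@@H]2[C@@]3(C)C1O | intermediate (not isolated)
19 | 1-[(tert-butyldimethylsilyl)oxy]longipin-8-ene-8-carbaldehyde (ring stereocentres as in 18) | O=CC=1CC(C)(C)[C@@H]2[C@H]3[C@@H](O[Si](C)(C)C(C)(C)C)C[C@H](C)[C@@H]2[C@@]3(C)C=1 | intermediate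
20 | tert-butyl(longipin-8-en-1-yloxy)dimethylsilane (ring stereocentres as in 18) | C=1CC(C)(C)[C@@H]2[C@H]3[C@@H](O[Si](C)(C)C(C)(C)C)C[C@H](C)[C@@H]2[C@@]3(C)C=1 | intermediate
21 | 1-[(tert-butyldimethylsilyl)oxy]longipin-8-en-7-one (ring stereocentres as in 18) | C=1C(=O)C(C)(C)[C@@H]2[C@H]3[C@@H](O[Si](C)(C)C(C)(C)C)C[C@H](C)[C@@H]2[C@@]3(C)C=1 | intermediate
22 | (7R)-1-[(tert-butyldimethylsilyl)oxy]longipin-8-en-7-ol (C7–OH on the side of C4) | C=1[C@@H](O)C(C)(C)[C@@H]2[C@H]3[C@@H](O[Si](C)(C)C(C)(C)C)C[C@H](C)[C@@H]2[C@@]3(C)C=1 | intermediate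
23 | (7R)-1,7-bis[(tert-butyldimethylsilyl)oxy]longipin-8-ene | C=1[C@@H](O[Si](C)(C)C(C)(C)C)C(C)(C)[C@@H]2[C@H]3[C@@H](O[Si](C)(C)C(C)(C)C)C[C@H](C)[C@@H]2[C@@]3(C)C=1 | intermediate
24 | 1,7-bis[(tert-butyldimethylsilyl)oxy]longipinane-8,9-diol (8-OH and 9-OH cis, on the side of C11; C7–O trans to them, on the side of C4) | O[C@@H]1[C@@H](O[Si](C)(C)C(C)(C)C)C(C)(C)[C@@H]2[C@H]3[C@@H](O[Si](C)(C)C(C)(C)C)C[C@H](C)[C@@H]2[C@@]3(C)[C@@H]1O | intermediate
25 | 1,7-bis[(tert-butyldimethylsilyl)oxy]longipinane-8,9-diyl bis[(2Z)-2-methylbut-2-enoate] (configuration as in 24) | C/C=C(/C)C(=O)O[C@@H]1[C@@H](O[Si](C)(C)C(C)(C)C)C(C)(C)[C@@H]2[C@H]3[C@@H](O[Si](C)(C)C(C)(C)C)C[C@H](C)[C@@H]2[C@@]3(C)[C@@H]1OC(=O)/C(C)=C\C | intermediate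
26 | 1-hydroxy-7-[(tert-butyldimethylsilyl)oxy]longipinane-8,9-diyl bis[(2Z)-2-methylbut-2-enoate] (configuration as in 24) | C/C=C(/C)C(=O)O[C@@H]1[C@@H](O[Si](C)(C)C(C)(C)C)C(C)(C)[C@@H]2[C@H]3[C@@H](O)C[C@H](C)[C@@H]2[C@@]3(C)[C@@H]1OC(=O)/C(C)=C\C | intermediate
27 | 7-[(tert-butyldimethylsilyl)oxy]-1-oxolongipinane-8,9-diyl bis[(2Z)-2-methylbut-2-enoate] (configuration as in 24) | C/C=C(/C)C(=O)O[C@@H]1[C@@H](O[Si](C)(C)C(C)(C)C)C(C)(C)[C@@H]2[C@H]3C(=O)C[C@H](C)[C@@H]2[C@@]3(C)[C@@H]1OC(=O)/C(C)=C\C | intermediate (not isolated)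
28 | 7-[(tert-butyldimethylsilyl)oxy]-1-oxolongipin-2-ene-8,9-diyl bis[(2Z)-2-methylbut-2-enoate] (configuration as in 29) | C/C=C(/C)C(=O)O[C@@H]1[C@@H](O[Si](C)(C)C(C)(C)C)C(C)(C)[C@@H]2[C@H]3C(=O)C=C(C)[C@@H]2[C@@]3(C)[C@@H]1OC(=O)/C(C)=C\C | intermediate
29 | (4R,5S,7S,8R,9S,10R,11R)-7-hydroxy-1-oxolongipin-2-ene-8,9-diyl bis[(2Z)-2-methylbut-2-enoate] (CNP0336239.1) | C/C=C(/C)C(=O)O[C@@H]1[C@@H](O)C(C)(C)[C@@H]2[C@H]3C(=O)C=C(C)[C@@H]2[C@@]3(C)[C@@H]1OC(=O)/C(C)=C\C | target

**Step count.** 21 steps in total. The longest linear sequence is 20 steps (from 1 through steps 1, 2 and 4–21); step 3 prepares the dienol ether 5 on the side.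

**The three steps most likely to fail, with fallbacks**

Step 12 (key step) is the most exposed. The tertiary radical may abstract the formyl hydrogen that sits across the four-membered ring, or open the cyclobutane by β-scission, before it meets acrolein; the iron enolate may also be protonated before the seven-membered aldol closure. The fallback separates the two bond formations and keeps the formyl group out of the radical step. It sets out from alcohol 15 and comes back at cycloheptene 20. Iron-hydride Giese addition of 15 to 1-phenyl-5-(ethenylsulfonyl)-1H-tetrazole (Fe(acac)3, PhSiH3, EtOH) should give the sulfone alcohol F1. Dess–Martin oxidation should give the sulfone aldehyde F2. KHMDS in THF (−78 °C to rt) should then close the ring by intramolecular Julia–Kocienski olefination to 20.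

Step 7 comes next. The alkene carries two allylic oxygen substituents and may be too poor a partner for the ketene, so that ketene oligomerisation wins, and facial control by the silyloxy centre may be incomplete. The fallback replaces the vinylketene by a more electrophilic keteniminium ion on a saturated chain. It sets out from ester 7 and comes back at 12. Conjugate reduction with Mg in MeOH should give methyl (5S,6E)-8-(benzyloxy)-5-[(tert-butyldimethylsilyl)oxy]-3,7-dimethyloct-6-enoate F3. Aminolysis with Me2AlNMe2 should give the N,N-dimethylamide F4. Tf2O and 2,4,6-collidine in 1,2-dichloroethane at 80 °C, followed by aqueous NaHCO3, should give the cyclobutanone F5 by intramolecular [2+2] cycloaddition and hydrolysis. Hydrogenolysis (H2, 10% Pd/C) then gives 12; the C2 epimers formed this way are both usable, because C2 becomes trigonal in step 20.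

Step 18 is the third. Acylation of the two hindered hydroxyl groups may stop at the mono-ester, and forcing conditions may isomerise the angeloyl group to the tigloyl group. The fallback builds the Z alkenes on the scaffold instead of transferring them. It sets out from diol 24 and comes back at 25. Esterification of 24 with 2-[bis(2,2,2-trifluoroethoxy)phosphoryl]propanoic acid (DCC, DMAP, CH2Cl2) should give the bis(phosphonopropanoate) F6. Still–Gennari olefination with acetaldehyde (KHMDS, 18-crown-6, THF, −78 °C) should then give 25.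

**Further compounds**

F1 | step 12 | [4-[(tert-butyldimethylsilyl)oxy]-2,7-dimethyl-6-[2-methyl-4-[(1-phenyl-1H-tetrazol-5-yl)sulfonyl]butan-2-yl]bicyclo[3.1.1]heptan-7-yl]methanol (ring configuration as in 15) | O=S(=O)(CCC(C)(C)[C@@H]1[C@H]2[C@@H](O[Si](C)(C)C(C)(C)C)C[C@H](C)[C@@H]1[C@@]2(C)CO)c1nnnn1-c1ccccc1
F2 | step 12 | 4-[(tert-butyldimethylsilyl)oxy]-2,7-dimethyl-6-[2-methyl-4-[(1-phenyl-1H-tetrazol-5-yl)sulfonyl]butan-2-yl]bicyclo[3.1.1]heptane-7-carbaldehyde (ring configuration as in 16) | O=S(=O)(CCC(C)(C)[C@@H]1[C@H]2[C@@H](O[Si](C)(C)C(C)(C)C)C[C@H](C)[C@@H]1[C@@]2(C)C=O)c1nnnn1-c1ccccc1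
F3 | step 7 | methyl (5S,6E)-8-(benzyloxy)-5-[(tert-butyldimethylsilyl)oxy]-3,7-dimethyloct-6-enoate (C3 epimers) | COC(=O)CC(C)C[C@H](O[Si](C)(C)C(C)(C)C)/C=C(\C)COCc1ccccc1
F4 | step 7 | (5S,6E)-8-(benzyloxy)-5-[(tert-butyldimethylsilyl)oxy]-N,N,3,7-tetramethyloct-6-enamide (C3 epimers) | CN(C)C(=O)CC(C)C[C@H](O[Si](C)(C)C(C)(C)C)/C=C(\C)COCc1ccccc1
F5 | step 7 | 7-[(benzyloxy)methyl]-4-[(tert-butyldimethylsilyl)oxy]-2,7-dimethylbicyclo[3.1.1]heptan-6-one (ring configuration as in 11; C2 epimers) | O=C1[C@H]2[C@@H](O[Si](C)(C)C(C)(C)C)CC(C)[C@@H]1[C@@]2(C)COCc1ccccc1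
F6 | step 18 | 1,7-bis[(tert-butyldimethylsilyl)oxy]longipinane-8,9-diyl bis[2-[bis(2,2,2-trifluoroethoxy)phosphoryl]propanoate] (ring configuration as in 24; epimers at the phosphonate α-carbons) | CC(P(=O)(OCC(F)(F)F)OCC(F)(F)F)C(=O)O[C@@H]1[C@@H](O[Si](C)(C)C(C)(C)C)C(C)(C)[C@@H]2[C@H]3[C@@H](O[Si](C)(C)C(C)(C)C)C[C@H](C)[C@@H]2[C@@]3(C)[C@@H]1OC(=O)C(C)P(=O)(OCC(F)(F)F)OCC(F)(F)F
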